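**Retrosynthetic overview**

1. Target 18 ⇐ 4α,5α‑epoxide 17 by base‑induced epoxide → allylic alcohol isomerisation (gives C5–OH and C4=CH2); 17 ⇐ methyl ketone 12 + dienyl phosphonate 15 (C11=C12, Horner–Wadsworth–Emmons).
2. 12 ⇐ bromo epoxide 9 (ozonolysis of isopropenyl, then C7 epimerisation to the equatorial acetyl) ⇐ 8 ⇐ 7 (OH‑directed epoxidation, then Appel inversion at C1).
3. Key disconnection C4=C5: 7 ⇐ 1,6‑diketone 5 by low‑valent‑titanium ketyl coupling and deoxygenation, which joins two carbonyl (acceptor) carbons and closes ring A.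
4. 5 ⇐ (S)‑carvone 1 + 4‑oxopentanal 2 by reductive aldol (quaternary C10 and carbinol C1).
5. Ring order: ring B comes with carvone; ring A is closed second, in the titanium step.

Convention (one assumption): eudesmane numbering is used for all compounds (C1 = CHBr, C4 = C=CH2 with C15, C5 = C–OH, C7 = side‑chain carbon, C10 = C–CH3, C11 = first side‑chain carbon; ring A = C1–C5,C10; ring B = C5–C10). β is the face of the C10 methyl group; the SMILES is read as 1β‑Br, 5α‑OH, 7β‑side chain, 10β‑CH3.

**Route**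

Step 1
Reactants: 1 (S)-(+)-carvone; 2 4-oxopentanal
Product: 5 (2S,5S)-2-methyl-2-[(1S)-4-oxo-1-(triethylsilyloxy)pentyl]-5-(prop-1-en-2-yl)cyclohexan-1-one, via lithium enolate 3 (not isolated), via lithium aldolate 4 (not isolated)
Conditions: LiBH(s-Bu)3 (1.05 equiv), THF, −78 °C; then 2, −78 °C, 30 min; then Et3SiOTf, −78 → 0 °C
Reagents that add atoms: triethylsilyl trifluoromethanesulfonate CC[Si](CC)(CC)OS(=O)(=O)C(F)(F)F
Why: Reductive aldol reaction — 1,4‑hydride delivery gives only the C5=C10 enolate, which attacks the aldehyde of 2 axially on the face cis to the pseudo‑equatorial isopropenyl group (sets C10 with the side arm cis to isopropenyl, the sense known from dihydrocarvone annulations) through a Zimmerman–Traxler chair in which the ring‑fixed E enolate gives the anti adduct (sets C1 with its oxygen trans to the C10 methyl on the later ring A), and silylation at −78 °C blocks retro‑aldol; minor diastereomers are removed by chromatography.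

Step 2
Reactants: 5 (2S,5S)-2-methyl-2-[(1S)-4-oxo-1-(triethylsilyloxy)pentyl]-5-(prop-1-en-2-yl)cyclohexan-1-one
Product: 7 7α-isopropenyl-4,10β-dimethyloctal-4-en-1α-ol, via silyl ether 6 (not isolated)
Conditions: TiCl3(DME)1.5 (8 equiv), Zn–Cu couple, DME, reflux, addition of 5 by syringe pump over 30 h; filtration; then PPTS (cat.), MeOH, rt
Reagents that add atoms: none
Why: McMurry coupling — low‑valent titanium reduces both carbonyl groups to ketyl radical anions, so the two normally electrophilic carbons C4 and C5 are joined through a donor‑type carbonyl carbon to a titanium pinacolate that is deoxygenated to the tetrasubstituted C4=C5 alkene (ring A closed, no stereocentre touched); the quaternary C10 excludes β‑elimination of the silyloxy group, and mild methanolysis then frees the 1α‑OH.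

Step 3
Reactants: 7 7α-isopropenyl-4,10β-dimethyloctal-4-en-1α-ol
Product: 8 4α,5α-epoxy-7α-isopropenyl-4β,10β-dimethyldecalin-1α-ol
Conditions: VO(acac)2 (5 mol %), t-BuOOH (1.5 equiv), CH2Cl2, 0 °C → rt
Reagents that add atoms: tert-butyl hydroperoxide CC(C)(C)OO
Why: Hydroxyl‑directed vanadium‑catalysed epoxidation of a homoallylic alcohol: the peroxide is delivered from the vanadium alkoxide of the pseudo‑axial 1α‑OH to the α‑face of C4=C5 (sets C4 and C5 with oxygen anti to the C10 methyl), and the undirected isopropenyl group does not react.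

Step 4
Reactants: 8 4α,5α-epoxy-7α-isopropenyl-4β,10β-dimethyldecalin-1α-ol
Product: 9 1β-bromo-4α,5α-epoxy-7α-isopropenyl-4β,10β-dimethyldecalin
Conditions: PPh3, CBr4, pyridine, CH2Cl2, 0 → 40 °C
Reagents that add atoms: carbon tetrabromide BrC(Br)(Br)Br
Why: Appel reaction: bromide displaces the axial alkoxyphosphonium group by SN2 with inversion to give the equatorial 1β‑bromide (sets C1), a substitution that is slow at this neopentyl centre but precedented for axial carbinols next to quaternary carbons, while pyridine keeps the epoxide from acid.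

Step 5
Reactants: 9 1β-bromo-4α,5α-epoxy-7α-isopropenyl-4β,10β-dimethyldecalin
Product: 12 7β-acetyl-1β-bromo-4α,5α-epoxy-4β,10β-dimethyldecalin, via ozonide 10 (not isolated), via 7α-acetyl epimer 11 (not isolated)
Conditions: O3, CH2Cl2, −78 °C; Me2S, −78 °C → rt; then NaOMe (0.2 equiv), MeOH, rt
Reagents that add atoms: ozone [O-][O+]=O
Why: Ozonolysis cleaves the only C=C bond to the methyl ketone, and catalytic methoxide then equilibrates C7 through the enolate from the axial 7α‑acetyl group (syn‑axial to the epoxide oxygen and H‑9α) to the equatorial 7β‑acetyl group, which sets the final C7 configuration under thermodynamic control.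

Step 6
Reactants: 13 diethyl allylphosphonate; 14 isoprene
Product: 15 diethyl [(2E)-4-methylpenta-2,4-dien-1-yl]phosphonate
Conditions: second-generation Grubbs catalyst RuCl2(=CHPh)(PCy3)(H2IMes) (3 mol %), 14 (5 equiv), CH2Cl2, 40 °C, sealed tube
Reagents that add atoms: none
Why: Olefin cross‑metathesis: the ruthenium carbene engages only the monosubstituted alkene of isoprene (the 1,1‑disubstituted end is inert) and the allylphosphonate, and gives the conjugated (E)‑dienyl phosphonate with loss of ethene.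

Step 7
Reactants: 12 7β-acetyl-1β-bromo-4α,5α-epoxy-4β,10β-dimethyldecalin; 15 diethyl [(2E)-4-methylpenta-2,4-dien-1-yl]phosphonate
Product: 17 1β-bromo-4α,5α-epoxy-4β,10β-dimethyl-7β-[(2E,4E)-6-methylhepta-2,4,6-trien-2-yl]decalin, via lithiated phosphonate 16 (not isolated)
Conditions: 15, LiN(SiMe3)2, THF–DMPU, −78 °C; then 12, −78 °C → rt
Reagents that add atoms: none
Why: Horner–Wadsworth–Emmons olefination of the methyl ketone with the α‑lithiated allylic phosphonate, in which the bulky ring carbon C7 and the dienyl chain take the trans positions of the new trisubstituted C11=C12 bond (mainly E; the minor Z isomer is removed on AgNO3‑impregnated silica).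

Step 8
Reactants: 17 1β-bromo-4α,5α-epoxy-4β,10β-dimethyl-7β-[(2E,4E)-6-methylhepta-2,4,6-trien-2-yl]decalin
Product: 18 (1R,4aR,6R,8aR)-1-bromo-8a-methyl-4-methylidene-6-[(2E,4E)-6-methylhepta-2,4,6-trien-2-yl]octahydronaphthalen-4a(2H)-ol
Conditions: Et2AlCl + Li(TMP) (TMP = 2,2,6,6-tetramethylpiperidide) → Et2Al(TMP) (4 equiv), toluene, 0 °C; then 17, 0 °C → rt; aq. KNaC4H4O6
Reagents that add atoms: none
Why: Yamamoto epoxide‑to‑allylic‑alcohol rearrangement: aluminium binds the epoxide oxygen and the hindered amide removes a syn proton from the most accessible β‑carbon, the C15 methyl group, with cleavage of the C4–O bond, so the C5–O bond and its α configuration are kept while the exocyclic C4=C15 bond forms, and the equatorial bromide has no anti‑periplanar hydrogen for E2.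

**Compound list**

1 | (S)-(+)-carvone, (5S)-2-methyl-5-(prop-1-en-2-yl)cyclohex-2-en-1-one | CC(=C)[C@H]1CC=C(C)C(=O)C1 | starting material
2 | 4-oxopentanal (levulinaldehyde) | CC(=O)CCC=O | starting material
3 | lithium (5S)-2-methyl-5-(prop-1-en-2-yl)cyclohex-1-en-1-olate | CC(=C)[C@H]1CCC(C)=C(O[Li])C1 | intermediate
4 | lithium (1S)-1-[(1S,4S)-1-methyl-2-oxo-4-(prop-1-en-2-yl)cyclohexyl]-4-oxopentan-1-olate | CC(=C)[C@H]1CC[C@@](C)([C@@H](O[Li])CCC(C)=O)C(=O)C1 | intermediate
5 | (2S,5S)-2-methyl-2-[(1S)-4-oxo-1-(triethylsilyloxy)pentyl]-5-(prop-1-en-2-yl)cyclohexan-1-one | CC(=C)[C@H]1CC[C@@](C)([C@@H](O[Si](CC)(CC)CC)CCC(C)=O)C(=O)C1 | intermediate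
6 | triethylsilyl ether of 7: 1α-(triethylsilyloxy)-7α-isopropenyl-4,10β-dimethyloctal-4-ene | CC(=C)[C@H]1CC[C@@]2(C)[C@@H](O[Si](CC)(CC)CC)CCC(C)=C2C1 | intermediate
7 | 7α-isopropenyl-4,10β-dimethyloctal-4-en-1α-ol, (1S,6S,8aR)-4,8a-dimethyl-6-(prop-1-en-2-yl)-1,2,3,5,6,7,8,8a-octahydronaphthalen-1-ol | CC(=C)[C@H]1CC[C@@]2(C)[C@@H](O)CCC(C)=C2C1 | intermediate
8 | 4α,5α-epoxy-7α-isopropenyl-4β,10β-dimethyldecalin-1α-ol | CC(=C)[C@H]1CC[C@@]2(C)[C@@H](O)CC[C@@]3(C)O[C@@]23C1 | intermediate
9 | 1β-bromo-4α,5α-epoxy-7α-isopropenyl-4β,10β-dimethyldecalin | CC(=C)[C@H]1CC[C@@]2(C)[C@H](Br)CC[C@@]3(C)O[C@@]23C1 | intermediate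
10 | secondary ozonide of 9: 1β-bromo-4α,5α-epoxy-4β,10β-dimethyl-7α-(3-methyl-1,2,4-trioxolan-3-yl)decalin (both trioxolane epimers) | CC4(OCOO4)[C@H]1CC[C@@]2(C)[C@H](Br)CC[C@@]3(C)O[C@@]23C1 | intermediate
11 | 7α-acetyl-1β-bromo-4α,5α-epoxy-4β,10β-dimethyldecalin | CC(=O)[C@H]1CC[C@@]2(C)[C@H](Br)CC[C@@]3(C)O[C@@]23C1 | intermediate
12 | 7β-acetyl-1β-bromo-4α,5α-epoxy-4β,10β-dimethyldecalin | CC(=O)[C@@H]1CC[C@@]2(C)[C@H](Br)CC[C@@]3(C)O[C@@]23C1 | intermediate
13 | diethyl allylphosphonate (diethyl prop-2-en-1-ylphosphonate) | C=CCP(=O)(OCC)OCC | starting material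
14 | isoprene (2-methylbuta-1,3-diene) | C=CC(C)=C | starting material
15 | diethyl [(2E)-4-methylpenta-2,4-dien-1-yl]phosphonate | CCOP(=O)(C/C=C/C(C)=C)OCC | intermediate
16 | α-lithio derivative of 15 | [Li]C(/C=C/C(C)=C)P(=O)(OCC)OCC | intermediate
17 | 1β-bromo-4α,5α-epoxy-4β,10β-dimethyl-7β-[(2E,4E)-6-methylhepta-2,4,6-trien-2-yl]decalin | C=C(C)/C=C/C=C(\C)[C@@H]1CC[C@@]2(C)[C@H](Br)CC[C@@]3(C)O[C@@]23C1 | intermediate
18 | (1R,4aR,6R,8aR)-1-bromo-8a-methyl-4-methylidene-6-[(2E,4E)-6-methylhepta-2,4,6-trien-2-yl]octahydronaphthalen-4a(2H)-ol | C=C(C)/C=C/C=C(\C)[C@@H]1CC[C@@]2(C)[C@H](Br)CCC(=C)[C@]2(O)C1 | target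

**Step count and risks**

Total step count: 8. Longest linear sequence: 7 (steps 1–5, 7 and 8, from 1); step 6 is the one-step side branch.

Most likely to fail, step 1: two stereocentres (C10, C1) are set at once on a tetrasubstituted enolate, and the lithium aldolate can revert before it is silylated. The fallback sets out from 1 and comes back to the route at 5. 1 is reduced with LiBH(s-Bu)3 and the enolate is trapped with Me3SiCl as (5S)-2-methyl-5-(prop-1-en-2-yl)-1-(trimethylsilyloxy)cyclohex-1-ene F1. A TiCl4-promoted Mukaiyama aldol addition of this silyl enol ether to 2 (CH2Cl2, −78 °C; open transition state, no reversible lithium aldolate) gives the free aldol (2S,5S)-2-[(1S)-1-hydroxy-4-oxopentyl]-2-methyl-5-(prop-1-en-2-yl)cyclohexan-1-one F2. It is purified from its diastereomers and silylated with Et3SiCl and imidazole to 5.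

Most likely to fail, step 4: SN2 at a neopentyl secondary carbinol competes with elimination and 1,2-methyl shift, and the tetrasubstituted epoxide is acid-sensitive. The fallback sets out from 8 and comes back at 9. Tf2O and pyridine (CH2Cl2, −40 °C) give the isolated sulfonate 4α,5α-epoxy-7α-isopropenyl-4β,10β-dimethyldecalin-1α-yl trifluoromethanesulfonate F3. It is displaced with inversion by the soluble, non-basic bromide source Bu4NBr in toluene at room temperature to give 9, with no phosphorus reagent or acid present.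

Most likely to fail, step 8: the proton could also be taken from C3 or C6 (regioisomeric allylic alcohols), and the aluminium amide meets a triene and a secondary bromide at the last stage. The fallback sets out from 17 and comes back at 18. Me3SiOTf and DBU in toluene at 0 °C (silyl activation of the epoxide oxygen, removal of a C15 proton by the amidine) give the silyl ether 1β-bromo-10β-methyl-4-methylidene-7β-[(2E,4E)-6-methylhepta-2,4,6-trien-2-yl]-5α-(trimethylsilyloxy)decalin F4. It is cleaved with K2CO3 in MeOH to 18.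

Further compounds
F1 | step 1 | (5S)-2-methyl-5-(prop-1-en-2-yl)-1-(trimethylsilyloxy)cyclohex-1-ene | CC(=C)[C@H]1CCC(C)=C(O[Si](C)(C)C)C1
F2 | step 1 | (2S,5S)-2-[(1S)-1-hydroxy-4-oxopentyl]-2-methyl-5-(prop-1-en-2-yl)cyclohexan-1-one | CC(=C)[C@H]1CC[C@@](C)([C@@H](O)CCC(C)=O)C(=O)C1
F3 | step 4 | 4α,5α-epoxy-7α-isopropenyl-4β,10β-dimethyldecalin-1α-yl trifluoromethanesulfonate | CC(=C)[C@H]1CC[C@@]2(C)[C@@H](OS(=O)(=O)C(F)(F)F)CC[C@@]3(C)O[C@@]23C1
F4 | step 8 | 1β-bromo-10β-methyl-4-methylidene-7β-[(2E,4E)-6-methylhepta-2,4,6-trien-2-yl]-5α-(trimethylsilyloxy)decalin | C=C(C)/C=C/C=C(\C)[C@@H]1CC[C@@]2(C)[C@H](Br)CCC(=C)[C@]2(O[Si](C)(C)C)C1
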